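**Strategy.** The piperidine ring N1–C2–C3–C4–C4a–C8a is cut into a C2–C3–C4–C4a 2-acetoxydiene and a C8a=N1 N-sulfonylimine, both carried on one acyclic chain and joined through C5–C8, the future carbocycle. One intramolecular imino Diels–Alder reaction closes both rings by forming N1–C2 and C4a–C8a. The tosyl and acetoxy groups are chosen so that base and oxygen then turn the adduct into a 2-methyl-3-pyridinol. The one preset ring stereocentre, C5, steers an all-syn hydrogenation that sets C2, C3, C4a and C8a. A Mitsunobu esterification inverts C3 while installing the dienoate. The precursor is an open-chain (2Z,4E)-dienyl acetate aldehyde.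

Key step: step 8

Remark: ring atoms carry quinoline numbers (N1, C2 with methyl, C3 with oxygen, C4, C4a, C5 with the side chain, C6–C8, C8a); the side chain is C1′–C8′.
Remark: Taniaphos is 1-[α-(dimethylamino)-2-(diphenylphosphino)benzyl]-2-(diphenylphosphino)ferrocene, C43H39FeNP2.
Assumption: the (R,R) antipode of Taniaphos is taken to give the 4S centre of 9; if the first run shows the opposite sense, the (S,S) ligand is used and nothing else changes.
Remark: the cycloadduct of step 8 is expected mainly as the trans-fused isomer, which is not the ring fusion of the target; the route therefore erases C2, C4a and C8a in step 9 and resets them by hydrogenation in step 10.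

Step 1
Reactants: 1 (R)-2-propyloxirane; 2 pent-4-enylmagnesium bromide
Product: 3 (R)-dec-1-en-7-ol
Conditions: CuI (10 mol %), THF, −30 → 0 °C; aq. NH4Cl
Reagents that add atoms: none
Why: Copper-catalysed SN2 opening of the terminal epoxide by the Grignard reagent at the CH2 carbon (epoxide ring opening) leaves the carbinol centre untouched, so C5′ (R) comes from the chiral pool.

Step 2
Reactants: 3 (R)-dec-1-en-7-ol
Product: 4 (R)-tert-butyl(dec-9-en-4-yloxy)dimethylsilane
Conditions: TBSCl, imidazole, DMF, 23 °C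
Reagents that add atoms: tert-butyldimethylsilyl chloride, CC(C)(C)[Si](C)(C)Cl
Why: Silyl ether formation masks the C5′ hydroxyl against the organometallic, basic and Mitsunobu steps and is removable by acid at the end.

Step 3
Reactants: 4 (R)-tert-butyl(dec-9-en-4-yloxy)dimethylsilane; 5 (E)-1,4-dibromobut-2-ene
Product: 6 tert-butyl{[(4R,9E)-11-bromoundec-9-en-4-yl]oxy}dimethylsilane
Conditions: second-generation Grubbs catalyst (3 mol %), 5 (3 equiv), CH2Cl2, 40 °C
Reagents that add atoms: none
Why: Olefin cross-metathesis of the terminal alkene with excess symmetrical dibromide should give the E allylic bromide, with the silyl ether inert.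

Step 4
Reactants: 6 tert-butyl{[(4R,9E)-11-bromoundec-9-en-4-yl]oxy}dimethylsilane; 7 2-(3-bromopropyl)-1,3-dioxolane
Product: 9 2-[(4S,9R)-9-(tert-butyldimethylsilyloxy)-4-ethenyldodecyl]-1,3-dioxolane, via Grignard reagent 8 (not isolated)
Conditions: 7, Mg, Et2O, 35 °C; then 6, CuBr·SMe2 (5 mol %), (R,R)-Taniaphos (6 mol %), CH2Cl2, −78 °C
Reagents that add atoms: none
Why: Copper-catalysed asymmetric allylic alkylation (SN2′) delivers the alkyl group to the γ-carbon and creates C5 as a vinyl-bearing centre whose configuration is set by the chiral diphosphine on copper; acetal and silyl ether tolerate the Grignard reagent at −78 °C.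

Step 5
Reactants: 9 2-[(4S,9R)-9-(tert-butyldimethylsilyloxy)-4-ethenyldodecyl]-1,3-dioxolane; 10 pent-1-en-3-one
Product: 11 (4E,6S,11R)-11-(tert-butyldimethylsilyloxy)-6-[3-(1,3-dioxolan-2-yl)propyl]tetradec-4-en-3-one
Conditions: second-generation Grubbs catalyst (5 mol %), 10 (3 equiv), CH2Cl2, 40 °C
Reagents that add atoms: none
Why: Cross-metathesis of the only terminal alkene with an electron-poor vinyl ketone should give the E enone selectively without touching the allylic stereocentre.

Step 6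
Reactants: 11 (4E,6S,11R)-11-(tert-butyldimethylsilyloxy)-6-[3-(1,3-dioxolan-2-yl)propyl]tetradec-4-en-3-one
Product: 13 (2Z,4E,6S,11R)-11-(tert-butyldimethylsilyloxy)-6-[3-(1,3-dioxolan-2-yl)propyl]tetradeca-2,4-dien-3-yl acetate, via lithium dienolate 12 (not isolated)
Conditions: LiN(SiMe3)2, THF/DMPU, −78 °C; then Ac2O, −78 → 0 °C
Reagents that add atoms: acetic anhydride, CC(=O)OC(C)=O
Why: Kinetic deprotonation at the ethyl CH2 rather than at the hindered γ C–H, then O-acetylation of the Z(O) enolate (enol ester formation), should give the (2Z)-2-acetoxydiene with the methyl group "outside" and C5 unchanged.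

Step 7
Reactants: 13 (2Z,4E,6S,11R)-11-(tert-butyldimethylsilyloxy)-6-[3-(1,3-dioxolan-2-yl)propyl]tetradeca-2,4-dien-3-yl acetate
Product: 14 (2Z,4E,6S,11R)-11-(tert-butyldimethylsilyloxy)-6-(4-oxobutyl)tetradeca-2,4-dien-3-yl acetate
Conditions: PPTS (0.2 equiv), acetone/H2O (9:1), 50 °C
Reagents that add atoms: water, O
Why: Mild acid-catalysed acetal hydrolysis frees the aldehyde, while the enol acetate and the secondary silyl ether hydrolyse much more slowly and should survive.

Step 8
Reactants: 14 (2Z,4E,6S,11R)-11-(tert-butyldimethylsilyloxy)-6-(4-oxobutyl)tetradeca-2,4-dien-3-yl acetate; 15 N-sulfinyl-4-methylbenzenesulfonamide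
Product: 17 (2R,4aS,5S,8aR)-5-[(5R)-5-(tert-butyldimethylsilyloxy)octyl]-2-methyl-1-tosyl-1,2,4a,5,6,7,8,8a-octahydroquinolin-3-yl acetate, via N-tosylimine 16 (not isolated)
Conditions: 15 (1.1 equiv), BF3·OEt2 (0.5 equiv), CH2Cl2 (0.01 M), −30 → 23 °C
Reagents that add atoms: none
Why: BF3-assisted condensation of the aldehyde with 15 (loss of SO2) gives the E N-sulfonylimine 16, whose activated C=N adds across C2 and C4a of the tethered s-cis (2Z,4E)-2-acetoxydiene in an asynchronous [4+2] cycloaddition in which the C4a–C8a bond leads. The closest known reaction type is the intramolecular imino Diels–Alder reaction of N-sulfonylimines generated in situ from dienyl aldehydes. The carbocycle closes by C4a–C8a bond formation through the four-carbon tether C5–C8 (type 1 mode, chair-like six-membered tether), and the piperidine ring is the [4+2] ring itself, closed by N1–C2 and C4a–C8a. C2 and C4a should come out cis because addition to the diene is suprafacial with the methyl group and C5 both "outside", while C8a and the face follow from the tether chair with the C5 chain equatorial and the sulfonyl group endo, which should favour the trans-fused isomer drawn. The step needs only regioselectivity (N to C2, C8a to C4a) and chemoselectivity: the tether secures the first against the weak directing bias of the acetoxy group, because the other orientation would need a bridged nine-membered ring, and the enol acetate is too poor a nucleophile for a competing Mannich reaction. Diastereoselectivity is not needed, since C2, C4a and C8a are erased in step 9 and every isomer gives the same pyridinol, while C5 is not touched.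

Step 9
Reactants: 17 (2R,4aS,5S,8aR)-5-[(5R)-5-(tert-butyldimethylsilyloxy)octyl]-2-methyl-1-tosyl-1,2,4a,5,6,7,8,8a-octahydroquinolin-3-yl acetate
Product: 20 (5S)-5-[(5R)-5-(tert-butyldimethylsilyloxy)octyl]-2-methyl-5,6,7,8-tetrahydroquinolin-3-ol, via sulfonamido ketone 18 (not isolated), via dihydropyridinol 19 (not isolated)
Conditions: K2CO3 (3 equiv), MeOH, 23 → 60 °C, O2 (1 atm)
Reagents that add atoms: none
Why: Methanolysis of the enol acetate gives the α-sulfonamido ketone, E1cB loss of toluenesulfinate from nitrogen forms C2=N1, and the dihydropyridinol is aromatised by oxygen (eliminative aromatisation), which erases C2, C4a and C8a but leaves C5 intact.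

Step 10
Reactants: 20 (5S)-5-[(5R)-5-(tert-butyldimethylsilyloxy)octyl]-2-methyl-5,6,7,8-tetrahydroquinolin-3-ol
Product: 21 (2S,3S,4aS,5S,8aR)-5-[(5R)-5-(tert-butyldimethylsilyloxy)octyl]-2-methyldecahydroquinolin-3-ol
Conditions: H2 (4 atm), PtO2 (10 mol %), AcOH, 23 °C; aq. NaOH work-up
Reagents that add atoms: none
Why: Heterogeneous all-syn hydrogenation of the protonated pyridine ring takes place on the face opposite the C5 chain, which sits pseudo-axial to avoid the peri C4–H, so H2, H3, H4a and H8a should all be delivered cis to H5, giving the cis-fused 2,3-cis amino alcohol.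

Step 11
Reactants: 21 (2S,3S,4aS,5S,8aR)-5-[(5R)-5-(tert-butyldimethylsilyloxy)octyl]-2-methyldecahydroquinolin-3-ol
Product: 22 tert-butyl (2S,3S,4aS,5S,8aR)-5-[(5R)-5-(tert-butyldimethylsilyloxy)octyl]-3-hydroxy-2-methyloctahydroquinoline-1(2H)-carboxylate
Conditions: Boc2O (2 equiv), Et3N, MeOH, 50 °C
Reagents that add atoms: di-tert-butyl dicarbonate, CC(C)(C)OC(=O)OC(=O)OC(C)(C)C
Why: Carbamate formation (Boc protection) blocks the secondary amine for the redox condensation; without DMAP the hindered alcohol should not be acylated.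

Step 12
Reactants: 23 (E)-hex-2-enal; 24 malonic acid
Product: 25 (2E,4E)-octa-2,4-dienoic acid
Conditions: pyridine, piperidine (cat.), 90 °C; aq. HCl
Reagents that add atoms: none
Why: Doebner–Knoevenagel condensation with decarboxylation gives the (2E,4E)-dienoic acid.

Step 13
Reactants: 22 tert-butyl (2S,3S,4aS,5S,8aR)-5-[(5R)-5-(tert-butyldimethylsilyloxy)octyl]-3-hydroxy-2-methyloctahydroquinoline-1(2H)-carboxylate; 25 (2E,4E)-octa-2,4-dienoic acid
Product: 26 tert-butyl (2S,3R,4aS,5S,8aR)-5-[(5R)-5-(tert-butyldimethylsilyloxy)octyl]-2-methyl-3-[(2E,4E)-octa-2,4-dienoyloxy]octahydroquinoline-1(2H)-carboxylate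
Conditions: PPh3, DIAD, toluene, 0 → 23 °C
Reagents that add atoms: none
Why: Mitsunobu esterification displaces the oxyphosphonium group at C3 by SN2 from the open face anti to the C2 methyl group, so the 3S alcohol becomes the 3R ester, trans to C2-Me, in the same step that installs the acyl group.

Step 14
Reactants: 26 tert-butyl (2S,3R,4aS,5S,8aR)-5-[(5R)-5-(tert-butyldimethylsilyloxy)octyl]-2-methyl-3-[(2E,4E)-octa-2,4-dienoyloxy]octahydroquinoline-1(2H)-carboxylate
Product: 27 lepadin H
Conditions: CF3CO2H/CH2Cl2/H2O (10:10:1), 0 → 23 °C; aq. NaHCO3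
Reagents that add atoms: none
Why: Acidolysis (global deprotection) removes the Boc group and the secondary silyl ether in one operation without touching the dienoate or any stereocentre, and the amine stays protonated until work-up, which should suppress O→N acyl shift.

**Compound list**

1 | (R)-2-propyloxirane | CCC[C@@H]1CO1 | starting material
2 | pent-4-enylmagnesium bromide (THF solution) | C=CCCC[Mg]Br | starting material
3 | (R)-dec-1-en-7-ol | C=CCCCC[C@H](O)CCC | intermediate
4 | (R)-tert-butyl(dec-9-en-4-yloxy)dimethylsilane | C=CCCCC[C@H](O[Si](C)(C)C(C)(C)C)CCC | intermediate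
5 | (E)-1,4-dibromobut-2-ene | BrC/C=C/CBr | starting material
6 | tert-butyl{[(4R,9E)-11-bromoundec-9-en-4-yl]oxy}dimethylsilane | BrC/C=C/CCCC[C@H](O[Si](C)(C)C(C)(C)C)CCC | intermediate
7 | 2-(3-bromopropyl)-1,3-dioxolane | BrCCCC1OCCO1 | starting material
8 | [3-(1,3-dioxolan-2-yl)propyl]magnesium bromide | Br[Mg]CCCC1OCCO1 | intermediate
9 | 2-[(4S,9R)-9-(tert-butyldimethylsilyloxy)-4-ethenyldodecyl]-1,3-dioxolane | C=C[C@@H](CCCC[C@H](O[Si](C)(C)C(C)(C)C)CCC)CCCC1OCCO1 | intermediate
10 | pent-1-en-3-one | C=CC(=O)CC | starting material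
11 | (4E,6S,11R)-11-(tert-butyldimethylsilyloxy)-6-[3-(1,3-dioxolan-2-yl)propyl]tetradec-4-en-3-one | CCC(=O)/C=C/[C@@H](CCCC[C@H](O[Si](C)(C)C(C)(C)C)CCC)CCCC1OCCO1 | intermediate
12 | lithium (2Z,4E)-dienolate of 11 | C/C=C(O[Li])/C=C/[C@@H](CCCC[C@H](O[Si](C)(C)C(C)(C)C)CCC)CCCC1OCCO1 | intermediate
13 | (2Z,4E,6S,11R)-11-(tert-butyldimethylsilyloxy)-6-[3-(1,3-dioxolan-2-yl)propyl]tetradeca-2,4-dien-3-yl acetate | C/C=C(OC(C)=O)/C=C/[C@@H](CCCC[C@H](O[Si](C)(C)C(C)(C)C)CCC)CCCC1OCCO1 | intermediate
14 | (2Z,4E,6S,11R)-11-(tert-butyldimethylsilyloxy)-6-(4-oxobutyl)tetradeca-2,4-dien-3-yl acetate | C/C=C(OC(C)=O)/C=C/[C@@H](CCCC[C@H](O[Si](C)(C)C(C)(C)C)CCC)CCCC=O | intermediate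
15 | N-sulfinyl-4-methylbenzenesulfonamide (also made from 4-methylbenzenesulfonamide and SOCl2) | Cc1ccc(cc1)S(=O)(=O)N=S=O | starting material
16 | (E)-N-tosylimine of aldehyde 14 | C/C=C(OC(C)=O)/C=C/[C@@H](CCCC[C@H](O[Si](C)(C)C(C)(C)C)CCC)CCC/C=N/S(=O)(=O)c1ccc(C)cc1 | intermediate
17 | (2R,4aS,5S,8aR)-5-[(5R)-5-(tert-butyldimethylsilyloxy)octyl]-2-methyl-1-tosyl-1,2,4a,5,6,7,8,8a-octahydroquinolin-3-yl acetate (expected main isomer; isomers at C2, C4a and C8a are carried on together) | CC(=O)OC1=C[C@@H]2[C@@H](CCCC[C@H](O[Si](C)(C)C(C)(C)C)CCC)CCC[C@H]2N(S(=O)(=O)c3ccc(C)cc3)[C@@H]1C | intermediate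
18 | (2R,4aR,5S,8aR)-5-[(5R)-5-(tert-butyldimethylsilyloxy)octyl]-2-methyl-1-tosyloctahydroquinolin-3(2H)-one | O=C1C[C@@H]2[C@@H](CCCC[C@H](O[Si](C)(C)C(C)(C)C)CCC)CCC[C@H]2N(S(=O)(=O)c3ccc(C)cc3)[C@@H]1C | intermediate
19 | (4aS,5S,8aR)-5-[(5R)-5-(tert-butyldimethylsilyloxy)octyl]-2-methyl-4a,5,6,7,8,8a-hexahydroquinolin-3-ol | OC1=C[C@@H]2[C@@H](CCCC[C@H](O[Si](C)(C)C(C)(C)C)CCC)CCC[C@H]2N=C1C | intermediate
20 | (5S)-5-[(5R)-5-(tert-butyldimethylsilyloxy)octyl]-2-methyl-5,6,7,8-tetrahydroquinolin-3-ol | Oc1cc2[C@@H](CCCC[C@H](O[Si](C)(C)C(C)(C)C)CCC)CCCc2nc1C | intermediate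
21 | (2S,3S,4aS,5S,8aR)-5-[(5R)-5-(tert-butyldimethylsilyloxy)octyl]-2-methyldecahydroquinolin-3-ol | O[C@H]1C[C@H]2[C@@H](CCCC[C@H](O[Si](C)(C)C(C)(C)C)CCC)CCC[C@H]2N[C@H]1C | intermediate
22 | tert-butyl (2S,3S,4aS,5S,8aR)-5-[(5R)-5-(tert-butyldimethylsilyloxy)octyl]-3-hydroxy-2-methyloctahydroquinoline-1(2H)-carboxylate | O[C@H]1C[C@H]2[C@@H](CCCC[C@H](O[Si](C)(C)C(C)(C)C)CCC)CCC[C@H]2N(C(=O)OC(C)(C)C)[C@H]1C | intermediate
23 | (E)-hex-2-enal | CCC/C=C/C=O | starting material
24 | malonic acid | OC(=O)CC(O)=O | starting material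
25 | (2E,4E)-octa-2,4-dienoic acid | CCC/C=C/C=C/C(=O)O | intermediate
26 | tert-butyl (2S,3R,4aS,5S,8aR)-5-[(5R)-5-(tert-butyldimethylsilyloxy)octyl]-2-methyl-3-[(2E,4E)-octa-2,4-dienoyloxy]octahydroquinoline-1(2H)-carboxylate | CCC/C=C/C=C/C(=O)O[C@@H]1C[C@H]2[C@@H](CCCC[C@H](O[Si](C)(C)C(C)(C)C)CCC)CCC[C@H]2N(C(=O)OC(C)(C)C)[C@H]1C | intermediate
27 | lepadin H, (2S,3R,4aS,5S,8aR)-5-[(5R)-5-hydroxyoctyl]-2-methyldecahydroquinolin-3-yl (2E,4E)-octa-2,4-dienoate | CCC/C=C/C=C/C(=O)O[C@@H]1C[C@H]2[C@@H](CCCC[C@H](O)CCC)CCC[C@H]2N[C@H]1C | target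

**Count.** Total: 14 steps. Longest linear sequence: 13 steps (steps 1–11, 13 and 14); step 12 is a one-step side branch.

**Steps most likely to fail**

Step 8. The acetoxy group lowers the reactivity of the diene toward the boron-bound sulfonylimine, so tautomerisation of 16 to the ene-sulfonamide or intermolecular addition may outrun ring closure. The fallback sets out from 14 and brings nitrogen in as ammonium chloride in aqueous ethanol at 70 °C. The unsubstituted iminium ion should undergo the intramolecular aza-Diels–Alder reaction in water without a Lewis acid and give the secondary amine (2R,4aS,5S,8aR)-5-[(5R)-5-(tert-butyldimethylsilyloxy)octyl]-2-methyl-1,2,4a,5,6,7,8,8a-octahydroquinolin-3-yl acetate F1. N-Chlorosuccinimide in CH2Cl2 converts it into the N-chloroamine (2R,4aS,5S,8aR)-1-chloro-5-[(5R)-5-(tert-butyldimethylsilyloxy)octyl]-2-methyl-1,2,4a,5,6,7,8,8a-octahydroquinolin-3-yl acetate F2. K2CO3 in methanol under oxygen then cleaves the acetate, eliminates HCl across N1–C2 and lets the dihydropyridinol autoxidise, which comes back to the route at 20.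

Step 9. Loss of sulfinate from nitrogen may stall at ketone 18, or autoxidation in base may run on to ring-oxidised products. The fallback sets out from 17 and uses its regiodefined enol acetate. N-Bromosuccinimide in aqueous THF at 0 °C brominates C4 and gives 4-bromo-5-[(5R)-5-(tert-butyldimethylsilyloxy)octyl]-2-methyl-1-tosyloctahydroquinolin-3(2H)-one F3 (epimers at C4). DBU in toluene at 60 °C then removes HBr across C4–C4a and toluenesulfinate across N1–C2, and the resulting 3-oxo-3,8a-dihydroquinoline tautomerises to 20 without any oxidant.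

Step 13. The oxyphosphonium ion at the hindered C3 may be captured too slowly by the weakly acidic dienoic acid, so elimination or attack by the Boc carbonyl oxygen may take over. The fallback sets out from 22 and separates inversion from acylation. A Mitsunobu reaction with the more acidic 4-nitrobenzoic acid gives the inverted ester tert-butyl (2S,3R,4aS,5S,8aR)-5-[(5R)-5-(tert-butyldimethylsilyloxy)octyl]-2-methyl-3-(4-nitrobenzoyloxy)octahydroquinoline-1(2H)-carboxylate F4. K2CO3 in methanol frees the axial alcohol tert-butyl (2S,3R,4aS,5S,8aR)-5-[(5R)-5-(tert-butyldimethylsilyloxy)octyl]-3-hydroxy-2-methyloctahydroquinoline-1(2H)-carboxylate F5. Yamaguchi esterification with 25 (2,4,6-trichlorobenzoyl chloride, Et3N, DMAP, toluene) comes back to the route at 26.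

**Further compounds**

F1 | step 8 | (2R,4aS,5S,8aR)-5-[(5R)-5-(tert-butyldimethylsilyloxy)octyl]-2-methyl-1,2,4a,5,6,7,8,8a-octahydroquinolin-3-yl acetate | CC(=O)OC1=C[C@@H]2[C@@H](CCCC[C@H](O[Si](C)(C)C(C)(C)C)CCC)CCC[C@H]2N[C@@H]1C
F2 | step 8 | (2R,4aS,5S,8aR)-1-chloro-5-[(5R)-5-(tert-butyldimethylsilyloxy)octyl]-2-methyl-1,2,4a,5,6,7,8,8a-octahydroquinolin-3-yl acetate | CC(=O)OC1=C[C@@H]2[C@@H](CCCC[C@H](O[Si](C)(C)C(C)(C)C)CCC)CCC[C@H]2N(Cl)[C@@H]1C
F3 | step 9 | (2R,4aR,5S,8aR)-4-bromo-5-[(5R)-5-(tert-butyldimethylsilyloxy)octyl]-2-methyl-1-tosyloctahydroquinolin-3(2H)-one (epimers at C4) | O=C1C(Br)[C@@H]2[C@@H](CCCC[C@H](O[Si](C)(C)C(C)(C)C)CCC)CCC[C@H]2N(S(=O)(=O)c3ccc(C)cc3)[C@@H]1C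
F4 | step 13 | tert-butyl (2S,3R,4aS,5S,8aR)-5-[(5R)-5-(tert-butyldimethylsilyloxy)octyl]-2-methyl-3-(4-nitrobenzoyloxy)octahydroquinoline-1(2H)-carboxylate | O=C(O[C@@H]1C[C@H]2[C@@H](CCCC[C@H](O[Si](C)(C)C(C)(C)C)CCC)CCC[C@H]2N(C(=O)OC(C)(C)C)[C@H]1C)c1ccc(cc1)[N+](=O)[O-]
F5 | step 13 | tert-butyl (2S,3R,4aS,5S,8aR)-5-[(5R)-5-(tert-butyldimethylsilyloxy)octyl]-3-hydroxy-2-methyloctahydroquinoline-1(2H)-carboxylate | O[C@@H]1C[C@H]2[C@@H](CCCC[C@H](O[Si](C)(C)C(C)(C)C)CCC)CCC[C@H]2N(C(=O)OC(C)(C)C)[C@H]1C
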